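**Plan**

1. Target ring numbering: C-1 C(Br)(CH2Cl), C-2 CHCl, C-3 CH2, C-4 CHCl, C-5 C(CH3)(CH=CHCl), C-6 CH2. Retrosynthesis: chloroalkene ⇒ alkyne; C-4–Cl ⇒ C-4 ketone (reduction, then SN2 inversion); C-5–CH3 ⇒ the CH2 of a cyclopropane on a C-4/C-5 silyl enol ether; CH2Cl ⇒ CHO.
2. The remaining cyclohexene is cut at C-1–C-6 and C-2–C-3 in one operation: a catalytic enantioselective Diels–Alder reaction of a 2-silyloxy-3-alkynylbuta-1,3-diene with (Z)-2-bromo-3-chloroprop-2-enal.
3. What makes this possible: C-3 and C-6 are unsubstituted ring CH2 groups in a 1,4 relation (the diene termini); C-4 and C-5 carry the later chlorine (as silyloxy) and the side chain (the inner diene carbons); Br on C-1 and Cl on C-2 are cis, as a Z dienophile delivers them. Formyl (activation, later CH2Cl), silyloxy (regiocontrol, later Cl) and alkyne (later chloroalkene) are the helpers.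
4. Forward order: diene 6 (three steps) and dienophile 8 (one step) are joined to cyclohexene 9, the only ring-forming step; then aldehyde reduction, directed cyclopropanation and opening (methyl group), two deoxychlorinations around a ketone reduction, and alkyne to (E)-chloroalkene.
5. Stereochemistry: the catalyst sets C-1 and the dienophile geometry relays C-2 in the same event; C-5 is relayed from C-1 by the hydroxymethyl-directed cyclopropanation; C-4 comes from a reagent-controlled ketone reduction and SN2 inversion; the E alkene from syn hydrozirconation.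

Key step: step 5

Assumption 1 (geometry of 8): chloride-mediated addition–elimination lets 8 settle as the isomer with chlorine trans to the formyl group (Z), taken to be the more stable one.

Assumption 2 (sense of induction): 8 binds to the (S)-oxazaborolidinium ion like other 2-substituted acroleins, so the open face is the one leading to (1R,6R)-9; the mirror-image catalyst would serve if the sense were opposite.

**Route**

Step 1
Reactants: 1 but-3-en-2-one
Product: 3 3-bromobut-3-en-2-one, via 3,4-dibromobutan-2-one 2 (not isolated)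
Conditions: Br2, CH2Cl2, −78 → 0 °C; then Et3N, 0 °C
Reagents that add atoms: bromine, BrBr
Why: Bromine adds across the enone C=C and triethylamine then removes HBr through the acidic α-proton (bromination–dehydrobromination), which leaves bromine on the α-carbon of the enone.

Step 2
Reactants: 3 3-bromobut-3-en-2-one; 4 ethynyltrimethylsilane
Product: 5 3-methylidene-5-(trimethylsilyl)pent-4-yn-2-one
Conditions: PdCl2(PPh3)2 (3 mol %), CuI (5 mol %), i-Pr2NEt, THF, 0 °C → rt
Reagents that add atoms: none
Why: Sonogashira coupling of the activated C(sp2)–Br bond of the α-bromo enone with the terminal alkyne should proceed under mild conditions, and the hindered tertiary amine does not add to the enone.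

Step 3
Reactants: 5 3-methylidene-5-(trimethylsilyl)pent-4-yn-2-one
Product: 6 2-(triisopropylsilyloxy)-3-[(trimethylsilyl)ethynyl]buta-1,3-diene
Conditions: i-Pr3SiOTf, Et3N, CH2Cl2, 0 °C
Reagents that add atoms: triisopropylsilyl trifluoromethanesulfonate, CC(C)[Si](C(C)C)(C(C)C)OS(=O)(=O)C(F)(F)F
Why: Soft enolisation (silyl triflate and amine) can only occur on the methyl side of the ketone and should give the 2-silyloxy diene, with the bulky silyl group chosen to survive the acidic catalyst of step 5.

Step 4
Reactants: 7 2-bromomalonaldehyde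
Product: 8 (Z)-2-bromo-3-chloroprop-2-enal
Conditions: (COCl)2, DMF (cat.), CH2Cl2, 0 °C → rt
Reagents that add atoms: oxalyl chloride, O=C(Cl)C(Cl)=O
Why: The enol of the 1,3-dialdehyde is converted by the Vilsmeier reagent into the vinylogous acid chloride (β-chloro enal formation from a 1,3-dicarbonyl compound), and reversible chloride addition–elimination should leave chlorine trans to the formyl group.

Step 5
Reactants: 6 2-(triisopropylsilyloxy)-3-[(trimethylsilyl)ethynyl]buta-1,3-diene; 8 (Z)-2-bromo-3-chloroprop-2-enal
Product: 9 (1R,6R)-1-bromo-6-chloro-4-(triisopropylsilyloxy)-3-[(trimethylsilyl)ethynyl]cyclohex-3-ene-1-carbaldehyde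
Conditions: (S)-3,3-diphenyl-1-(2-methylphenyl)tetrahydro-1H,3H-pyrrolo[1,2-c][1,3,2]oxazaborole (20 mol %), Tf2NH (16 mol %), CH2Cl2, −78 → −40 °C
Reagents that add atoms: none
Why: The N-protonated oxazaborolidine binds the formyl oxygen of 8 and lowers its LUMO, and the diene adds in a concerted, asynchronous [4π+2π] cycloaddition in which the CH2 of the silyl enol ether bonds to the β-carbon (C-6 of 9) while the other terminus closes onto the α-carbon (C-1). The closest known reaction type is the catalytic enantioselective Diels–Alder reaction of 2-bromoacrolein and its β-substituted relatives with 2-silyloxy-1,3-dienes under chiral oxazaborolidinium catalysis. The cyclohexene ring is closed by intermolecular [4+2] cycloaddition, suprafacial on both partners, which forms C-1–C-2 and C-5–C-6 of 9 together. The quaternary C-1 (Br, CHO) is set by the catalyst, which holds the s-trans enal by the B–O bond and a formyl C–H···O contact and covers one of its faces with an aryl group, and C-6 follows stereospecifically from the Z geometry of 8, so that Br and Cl end cis. The step needs regioselectivity (silyloxy carbon 1,4 to the formyl-bearing carbon), secured because the oxygen donor outweighs the alkynyl group in fixing the larger HOMO coefficient, and chemoselectivity for cycloaddition over conjugate addition with loss of chloride, secured by the low temperature and the concerted pathway.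

Step 6
Reactants: 9 (1R,6R)-1-bromo-6-chloro-4-(triisopropylsilyloxy)-3-[(trimethylsilyl)ethynyl]cyclohex-3-ene-1-carbaldehyde
Product: 10 [(1R,6R)-1-bromo-6-chloro-4-(triisopropylsilyloxy)-3-[(trimethylsilyl)ethynyl]cyclohex-3-en-1-yl]methanol
Conditions: NaBH4, MeOH/CH2Cl2, −40 °C; pH 7 buffer
Reagents that add atoms: none
Why: Borohydride 1,2-reduction of the non-enolisable α-bromo aldehyde should leave the silyl enol ether, alkyne and halides untouched at low temperature, and the buffered quench prevents closure of the bromohydrin to an epoxide.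

Step 7
Reactants: 10 [(1R,6R)-1-bromo-6-chloro-4-(triisopropylsilyloxy)-3-[(trimethylsilyl)ethynyl]cyclohex-3-en-1-yl]methanol
Product: 12 (2S,4R,5R)-4-bromo-5-chloro-4-(hydroxymethyl)-2-methyl-2-[(trimethylsilyl)ethynyl]cyclohexan-1-one, via siloxycyclopropane 11 (not isolated)
Conditions: Et2Zn, CH2I2, CH2Cl2, 0 °C → rt; then HCl, MeOH, 0 °C → rt
Reagents that add atoms: diiodomethane, ICI
Why: Simmons–Smith cyclopropanation of the electron-rich silyl enol ether is delivered by the zinc alkoxide of the hydroxymethyl group to its own face, which is also the face away from the pseudoaxial C–Br bond, and acid then opens the siloxycyclopropane at the C(O)–CH2 bond with protonation of CH2, so the new methyl group ends cis to the hydroxymethyl group on a quaternary carbon without any enolate that could expel the β-chloride.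

Step 8
Reactants: 12 (2S,4R,5R)-4-bromo-5-chloro-4-(hydroxymethyl)-2-methyl-2-[(trimethylsilyl)ethynyl]cyclohexan-1-one
Product: 13 (2S,4R,5R)-4-bromo-5-chloro-4-(chloromethyl)-2-methyl-2-[(trimethylsilyl)ethynyl]cyclohexan-1-one
Conditions: PPh3, N-chlorosuccinimide, CH2Cl2, 0 → 40 °C
Reagents that add atoms: N-chlorosuccinimide, O=C1CCC(=O)N1Cl
Why: Appel-type deoxychlorination runs through an alkoxyphosphonium chloride ion pair in which chloride sits at the oxygen-bearing carbon and should collapse there even if the neighbouring bromine bridges, so that bromine keeps its place and configuration on the ring carbon while the ketone is inert to this reagent pair.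

Step 9
Reactants: 13 (2S,4R,5R)-4-bromo-5-chloro-4-(chloromethyl)-2-methyl-2-[(trimethylsilyl)ethynyl]cyclohexan-1-one
Product: 14 (1R,2S,4R,5R)-4-bromo-5-chloro-4-(chloromethyl)-2-methyl-2-[(trimethylsilyl)ethynyl]cyclohexan-1-ol
Conditions: (S)-1-methyl-3,3-diphenyltetrahydro-1H,3H-pyrrolo[1,2-c][1,3,2]oxazaborole (0.5 equiv), catecholborane, toluene, −78 → −40 °C; aq. NH4Cl
Reagents that add atoms: none
Why: In this Corey–Bakshi–Shibata reduction the ketone binds anti to its quaternary α-carbon and hydride is delivered by reagent control to the Si face, the face that carries the alkynyl group, which should give the alcohol with OH cis to the methyl group under non-basic conditions that spare the β-chloro ketone.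

Step 10
Reactants: 14 (1R,2S,4R,5R)-4-bromo-5-chloro-4-(chloromethyl)-2-methyl-2-[(trimethylsilyl)ethynyl]cyclohexan-1-ol
Product: 16 {[(1S,2S,4R,5R)-5-bromo-2,4-dichloro-5-(chloromethyl)-1-methylcyclohexyl]ethynyl}trimethylsilane, via secondary triflate 15 (not isolated)
Conditions: Tf2O, 2,6-lutidine, CH2Cl2, −40 °C; then Bu4NCl, −40 °C → rt
Reagents that add atoms: tetrabutylammonium chloride, CCCC[N+](CCCC)(CCCC)CCCC.[Cl-]
Why: SN2 displacement of the triflate by chloride with inversion: in the chair that keeps the slim alkynyl group and the bromine axial the triflate is axial, so chloride enters along the equatorial trajectory and should place chlorine cis to the alkynyl group and to the other ring chlorine.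

Step 11
Reactants: 16 {[(1S,2S,4R,5R)-5-bromo-2,4-dichloro-5-(chloromethyl)-1-methylcyclohexyl]ethynyl}trimethylsilane
Product: 17 (1R,2R,4S,5S)-1-bromo-2,4-dichloro-1-(chloromethyl)-5-ethynyl-5-methylcyclohexane
Conditions: K2CO3 (cat.), MeOH/CH2Cl2, 0 °C
Reagents that add atoms: none
Why: Carbonate-catalysed methanolysis of the C(sp)–Si bond is fast at 0 °C and far milder than what elimination of the tertiary bromide would need.

Step 12
Reactants: 17 (1R,2R,4S,5S)-1-bromo-2,4-dichloro-1-(chloromethyl)-5-ethynyl-5-methylcyclohexane
Product: 19 (1R,2R,4S,5S)-1-bromo-2,4-dichloro-1-(chloromethyl)-5-[(E)-2-chloroethenyl]-5-methylcyclohexane, via (E)-alkenylzirconocene chloride 18 (not isolated)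
Conditions: Cp2Zr(H)Cl, CH2Cl2, rt; then N-chlorosuccinimide, 0 °C
Reagents that add atoms: N-chlorosuccinimide, O=C1CCC(=O)N1Cl
Why: Hydrozirconation of the terminal alkyne is a syn addition that puts zirconium on the terminal carbon, and cleavage of the C–Zr bond by N-chlorosuccinimide proceeds with retention, so only the (E)-chloroalkene should form (hydrozirconation–halogenation).

**Compound list**

1 | but-3-en-2-one (methyl vinyl ketone) | CC(=O)C=C | starting material
2 | 3,4-dibromobutan-2-one (racemic) | CC(=O)C(Br)CBr | intermediate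
3 | 3-bromobut-3-en-2-one | CC(=O)C(Br)=C | intermediate
4 | ethynyltrimethylsilane | C#C[Si](C)(C)C | starting material
5 | 3-methylidene-5-(trimethylsilyl)pent-4-yn-2-one | CC(=O)C(=C)C#C[Si](C)(C)C | intermediate
6 | 2-(triisopropylsilyloxy)-3-[(trimethylsilyl)ethynyl]buta-1,3-diene | C=C(O[Si](C(C)C)(C(C)C)C(C)C)C(=C)C#C[Si](C)(C)C | intermediate
7 | 2-bromomalonaldehyde (2-bromopropanedial) | O=CC(Br)C=O | starting material
8 | (Z)-2-bromo-3-chloroprop-2-enal (Br and Cl cis) | Cl/C=C(\Br)C=O | intermediate
9 | (1R,6R)-1-bromo-6-chloro-4-(triisopropylsilyloxy)-3-[(trimethylsilyl)ethynyl]cyclohex-3-ene-1-carbaldehyde (Br and Cl cis) | O=C[C@]1(Br)CC(C#C[Si](C)(C)C)=C(O[Si](C(C)C)(C(C)C)C(C)C)C[C@H]1Cl | intermediate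
10 | [(1R,6R)-1-bromo-6-chloro-4-(triisopropylsilyloxy)-3-[(trimethylsilyl)ethynyl]cyclohex-3-en-1-yl]methanol | OC[C@]1(Br)CC(C#C[Si](C)(C)C)=C(O[Si](C(C)C)(C(C)C)C(C)C)C[C@H]1Cl | intermediate
11 | [3-bromo-4-chloro-6-(triisopropylsilyloxy)-1-[(trimethylsilyl)ethynyl]bicyclo[4.1.0]heptan-3-yl]methanol, cyclopropane CH2 cis to CH2OH, C-3 and C-4 as in 10 | OC[C@]1(Br)C[C@]2(C#C[Si](C)(C)C)C[C@]2(O[Si](C(C)C)(C(C)C)C(C)C)C[C@H]1Cl | intermediate
12 | (2S,4R,5R)-4-bromo-5-chloro-4-(hydroxymethyl)-2-methyl-2-[(trimethylsilyl)ethynyl]cyclohexan-1-one (CH3 cis to CH2OH) | C[C@@]1(C#C[Si](C)(C)C)C[C@@](Br)(CO)[C@H](Cl)CC1=O | intermediate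
13 | (2S,4R,5R)-4-bromo-5-chloro-4-(chloromethyl)-2-methyl-2-[(trimethylsilyl)ethynyl]cyclohexan-1-one | C[C@@]1(C#C[Si](C)(C)C)C[C@@](Br)(CCl)[C@H](Cl)CC1=O | intermediate
14 | (1R,2S,4R,5R)-4-bromo-5-chloro-4-(chloromethyl)-2-methyl-2-[(trimethylsilyl)ethynyl]cyclohexan-1-ol (OH cis to CH3) | C[C@@]1(C#C[Si](C)(C)C)C[C@@](Br)(CCl)[C@H](Cl)C[C@H]1O | intermediate
15 | (1R,2S,4R,5R)-4-bromo-5-chloro-4-(chloromethyl)-2-methyl-2-[(trimethylsilyl)ethynyl]cyclohexyl trifluoromethanesulfonate | C[C@@]1(C#C[Si](C)(C)C)C[C@@](Br)(CCl)[C@H](Cl)C[C@H]1OS(=O)(=O)C(F)(F)F | intermediate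
16 | {[(1S,2S,4R,5R)-5-bromo-2,4-dichloro-5-(chloromethyl)-1-methylcyclohexyl]ethynyl}trimethylsilane | C[C@@]1(C#C[Si](C)(C)C)C[C@@](Br)(CCl)[C@H](Cl)C[C@@H]1Cl | intermediate
17 | (1R,2R,4S,5S)-1-bromo-2,4-dichloro-1-(chloromethyl)-5-ethynyl-5-methylcyclohexane | C[C@@]1(C#C)C[C@@](Br)(CCl)[C@H](Cl)C[C@@H]1Cl | intermediate
18 | chlorobis(cyclopentadienyl){(E)-2-[(1S,2S,4R,5R)-5-bromo-2,4-dichloro-5-(chloromethyl)-1-methylcyclohexyl]ethenyl}zirconium | C[C@@]1(/C=C/[Zr](Cl)(C2C=CC=C2)C2C=CC=C2)C[C@@](Br)(CCl)[C@H](Cl)C[C@@H]1Cl | intermediate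
19 | (1R,2R,4S,5S)-1-bromo-2,4-dichloro-1-(chloromethyl)-5-[(E)-2-chloroethenyl]-5-methylcyclohexane | C[C@@]1(/C=C/Cl)C[C@@](Br)(CCl)[C@H](Cl)C[C@@H]1Cl | target

**Count and risks**

Total step count: 12. Longest linear sequence: 11 steps (steps 1–3 and 5–12).

Most likely to fail:

- Step 5. What may go wrong: stepwise conjugate addition of the silyl enol ether terminus followed by loss of chloride from the vinylogous acid chloride, or weak face selection, under the strongly acidic catalyst. Fallback: 6 and 8 are heated without any acid (toluene, 60 °C), where the concerted thermal cycloaddition should give the racemate, that is 9 together with its mirror image, the (1S,6S)-aldehyde F1. Reduction as in step 6 should then give 10 and the (1S,6S)-bromohydrin F2. A lipase-catalysed kinetic resolution (lipase from Burkholderia cepacia, vinyl acetate, t-BuOMe, 30 °C; enzyme and sense to be fixed by screening) is used to acylate the unwanted antipode to the (1S,6S)-acetate F3. Unreacted 10 is separated by chromatography and the route is rejoined at 10.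

- Step 8. What may go wrong: neighbouring-group participation of the tertiary bromine, with opening of the bridged bromonium ion by chloride at the ring carbon (1,2-bromine shift to a tertiary chloride and a bromomethyl group). Fallback: starting from 12, the alcohol is converted with SOCl2 (no base, CH2Cl2, −20 °C, HCl swept out with N2) into the alkyl chlorosulfite F4. This is heated in toluene (80 °C) so that SO2 is lost and chlorine is returned from the leaving group itself to the carbon it leaves (internal return), not supplied as free chloride that can reach the ring carbon. This should give 13, where the route is rejoined.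

- Step 10. What may go wrong: E2 elimination of the axial triflate, or ionisation with 1,2-shift from the quaternary neighbour, in competition with a slow SN2 displacement. Fallback: starting from 13, the ketone is converted into the alkenyl chloride F5 ((PhO)3P, Cl2, Et3N, CH2Cl2, −20 °C), which can only form towards the CH2 side because the other α-carbon is quaternary. Hydrogen-atom-transfer hydrogenation (Mn(dpm)3, that is tris(2,2,6,6-tetramethylheptane-3,5-dionato)manganese, cat., PhSiH3, t-BuOOH, i-PrOH, rt) then adds a hydrogen atom to the CH terminus and delivers the second hydrogen axially to the α-chloro radical. This should leave chlorine equatorial and cis to the alkynyl group, that is 16, where the route is rejoined (steps 9 and 10 are replaced).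

**Further compounds**

F1 | step 5 | (1S,6S)-1-bromo-6-chloro-4-(triisopropylsilyloxy)-3-[(trimethylsilyl)ethynyl]cyclohex-3-ene-1-carbaldehyde | O=C[C@@]1(Br)CC(C#C[Si](C)(C)C)=C(O[Si](C(C)C)(C(C)C)C(C)C)C[C@@H]1Cl
F2 | step 5 | [(1S,6S)-1-bromo-6-chloro-4-(triisopropylsilyloxy)-3-[(trimethylsilyl)ethynyl]cyclohex-3-en-1-yl]methanol | OC[C@@]1(Br)CC(C#C[Si](C)(C)C)=C(O[Si](C(C)C)(C(C)C)C(C)C)C[C@@H]1Cl
F3 | step 5 | [(1S,6S)-1-bromo-6-chloro-4-(triisopropylsilyloxy)-3-[(trimethylsilyl)ethynyl]cyclohex-3-en-1-yl]methyl acetate | CC(=O)OC[C@@]1(Br)CC(C#C[Si](C)(C)C)=C(O[Si](C(C)C)(C(C)C)C(C)C)C[C@@H]1Cl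
F4 | step 8 | [(1R,2R,5S)-1-bromo-2-chloro-5-methyl-4-oxo-5-[(trimethylsilyl)ethynyl]cyclohexyl]methyl chlorosulfite | C[C@@]1(C#C[Si](C)(C)C)C[C@@](Br)(COS(=O)Cl)[C@H](Cl)CC1=O
F5 | step 10 | {[(1S,4R,5R)-5-bromo-2,4-dichloro-5-(chloromethyl)-1-methylcyclohex-2-en-1-yl]ethynyl}trimethylsilane | C[C@@]1(C#C[Si](C)(C)C)C[C@@](Br)(CCl)[C@H](Cl)C=C1Cl
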